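# Synthesis proposal for (2S)-5,7-dihydroxy-2-{3-[(E)-3-hydroxy-3-methylbut-1-enyl]-4-methoxy-5-(3-methylbut-2-enyl)phenyl}chroman-4-one (10)

## Analysis of the target

The target 10 is a flavanone, a chroman-4-one in which the phloroglucinol-derived ring A (hydroxyls at C5 and C7) is fused to the dihydropyranone ring C, and C2 of ring C carries the aryl ring B. Ring B is a 1,3,4,5-tetrasubstituted benzene: its 4'-oxygen is a methyl ether, flanked at C3' by a prenyl group (3-methylbut-2-enyl) and at C5' by an (E)-3-hydroxy-3-methylbut-1-enyl group. C2 is the only stereocentre and is S (O1 > C1' > C3 > H); the only other stereo-element is the E double bond of the oxidised chain, so no relative configuration has to be controlled. C2 is benzylic, bonded to O1 and β to the C4 carbonyl, so it is lost by retro-oxa-Michael opening of ring C under base, most easily while ring B still has a free 4'-hydroxyl. The tertiary allylic alcohol is conjugated with ring B and ionises or dehydrates in acid, the prenyl alkene is open to electrophiles, the 7-hydroxyl is the most acidic phenol, and the 5-hydroxyl is held in a hydrogen bond to C4=O. The difficulty lies in placement rather than in the skeleton: two five-carbon chains must go onto ring B although C6 and C8 of ring A are far more nucleophilic, the two chains must then be made different, and the hindered 4'-oxygen must be methylated beside a more reactive 7-hydroxyl, all without opening ring C. The strategy rests on the fact that both chains are isoprene units on the two carbons ortho to O4' (C3' and C5'), differing only by an allylic oxidation with double-bond shift, and that removing them and the O-methyl group leaves (2S)-naringenin 3 with C2 already in place.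

## Retrosynthetic reasoning

**10 to 9 (O7–Si).** The target is traced first to its 7-O-triisopropylsilyl ether 9. No skeletal bond is cut. The 7-oxygen must stay masked through every step in which a phenol could react, because it is the most acidic and least hindered oxygen of the molecule. The forward step is a buffered desilylation that neither ionises the tertiary allylic alcohol nor opens ring C.

**9 to 7 through 8 (C–O at the tertiary carbon, with return of the double bond).** The E-configured CH=CH–C(CH3)2–OH unit is the retron of a Schenck ene photooxygenation followed by reduction of the O–O bond of hydroperoxide 8. Undoing it turns the oxidised chain back into a prenyl group and makes the two chains of ring B identical in 7. The gain is that both chains can then come from one reagent. The price is that the forward reaction must oxidise only one of two equivalent prenyl groups and must take a benzylic hydrogen rather than a methyl hydrogen.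

**7 to 6 (O4'–CH3).** The methyl ether is cut next. It has to be in place before the oxidation, because a free 4'-hydroxyl ortho to the new allylic alcohol would cyclise onto it. It has to follow the silylation, because the 7-hydroxyl would otherwise be methylated first. The forward reaction must methylate a hindered, weakly acidic phenol under close to neutral conditions, since a ring B phenoxide is what triggers ring opening at C2.

**6 to 5 (O7–Si).** Removing the silyl group gives the triphenol 5. The forward silylation relies on the gradation of the three hydroxyls: the 7-hydroxyl is acidic and free, the 5-hydroxyl is chelated, and the 4'-hydroxyl is shielded by two ortho chains.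

**5 to 3 and 2 through 4 (C3'–CH2 and C5'–CH2).** These two aryl–CH2 bonds are the only carbon–carbon bonds of 5 that are not already present in (2S)-naringenin 3. Cutting them removes all skeletal construction from the route and turns C2 into a purchased stereocentre. The forward reaction has to deliver an electrophilic dimethylallyl unit twice, each from its own molecule of the diphosphate 2, to ring B ortho to the 4'-hydroxyl, and not to C6, C8 or an oxygen. No chemical electrophile does this, so the step is given to an aromatic prenyltransferase, which passes through the mono-prenyl compound 4.

**2 to 1 (allylic C–O).** The diphosphate 2 is cut at its allylic C–O bond to the bromide 1. The forward reaction is a simple displacement, so the preparation of both key-step partners carries little risk.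

## Alternatives that were turned down

**Alternative 1:** The disconnection is the aryl ether bond O1–C8a of ring C. In the forward direction the open-chain (S)-benzylic alcohol A1 would be cyclised with Pd(OAc)2, a bulky di-tert-butyl biarylphosphine and K3PO4 to the protected flavan-4-ol A2. A1 carries C8a of ring A as an aryl triflate and C4 as a triethylsilyl-protected carbinol.

- For it: C2 is set before ring closure and is not touched by C–O reductive elimination. No flavanone exists until the end, so the retro-oxa-Michael pathway is absent for most of the route. The two ring B chains would be introduced one at a time on a ring B building block, so the statistical differentiation of two equal prenyl groups that burdens the chosen route does not arise. On that point this alternative is clearly stronger.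
- Against it: the palladium alkoxide of a secondary benzylic alcohol has a β-hydrogen at C2 and can collapse by β-hydride elimination to an aryl ketone instead of forming the ether. The triflate sits on an electron-rich ring next to the branched side chain, which slows oxidative addition and invites S–O cleavage by the phosphate base. A2 is still three operations from the target: selective loss of the triethylsilyl group, oxidation at C4, and removal of two aryl silyl ethers beside the ionisable tertiary alcohol.
- Comparison: making A1 needs an enantioselective step and the differentiation of three phloroglucinol oxygens, so the count would run well into double figures against six steps here. In place of built-in ring B regiocontrol, the chosen strategy offers a purchased ring system and a purchased C2.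

**Alternative 2:** The disconnection is the acyl–aryl bond C4–C4a. In the forward direction t-BuLi would effect bromine–lithium exchange at C4a of the bromo aryl ether A3, and the aryllithium would attack the Weinreb amide to close ring C and give the flavanone bis(allyl) ether A4.

- For it: the ketone is formed directly at the right oxidation level, the Weinreb amide stops over-addition, the cyclisation is fast at low temperature, and A4 is only a double de-allylation from the target. Its endgame is as short as that of the chosen route, and ring B is again built with its two chains already different.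
- Against it: A3 is a β-aryloxy amide and can lose the ring A phenoxide by E1cB elimination, the same retro-oxa-Michael weakness as the flavanone but in an acyclic form. t-BuLi must also tolerate a free tertiary alcohol (an extra equivalent and a lithium alkoxide), two allyl ethers prone to α-lithiation and Wittig rearrangement, and benzylic and allylic hydrogens. The C2–O bond of A3 would have to be made with stereocontrol, most plausibly by inversion at an electron-rich benzylic carbinol with a hindered ortho-bromophenol, where ionisation erodes the configuration.
- Comparison: the alternative is equal in endgame length and stronger in ring B regiocontrol. The chosen strategy instead never forms or breaks a bond at C2 and needs no organolithium chemistry in the presence of the side chains.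

**Alternative 3:** The disconnection is C2–C3. In the forward direction Rh2(PTTL)4 (enantiomer chosen for the 2S configuration of the product) would decompose the diazoketone A5, and the carbenoid at C3 would insert into one enantiotopic hydrogen of the benzylic OCH2 group, closing ring C and creating C2 in one step to give the tris(silyl) ether A6.

- For it: this is the most direct creation of the stereocentre, from an achiral and convergent precursor, and it is catalytic. It does not depend on the optical purity of a purchased natural product, and on that point it is stronger than the chosen route.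
- Against it: insertion here must form a six-membered ring, which is less favoured than five-membered closure. The ether oxygen O1 is placed to attack the carbenoid and form a five-membered oxonium ylide, whose [1,2]-benzyl shift would contract the ring to a benzofuranone skeleton. An acceptor-only carbenoid from a diazomethyl ketone is very reactive and hard to steer enantioselectively. The prenyl and styrenyl alkenes of ring B are open to cyclopropanation, and the silyloxy group ortho to the diazoketone crowds the catalyst.
- Comparison: several chemoselectivities and the enantioselectivity would all have to succeed in one step, and the precursor still takes many steps to make. The chosen strategy has no step in which C2 is created, so the only stereochemical question is retention.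

Key step: step 2

Remark on the chemistry: (2S)-naringenin 3 is taken as purchasable in enantiopure form, with its optical purity checked by chiral HPLC before use. Diphosphates are drawn as free acids, although 2 is handled as its ammonium salt.

## Route

**Step 1**
Reactants: 1 1-bromo-3-methylbut-2-ene (prenyl bromide)
Product: 2 dimethylallyl diphosphate (3-methylbut-2-enyl diphosphate; isolated as its tris(ammonium) salt)
Conditions: (n-Bu4N)3HP2O7 (2 equiv), MeCN, rt; cation-exchange resin (NH4+ form), aq NH4HCO3; cellulose chromatography, lyophilisation
Reagents that add atoms: tris(tetrabutylammonium) hydrogen diphosphate, CCCC[N+](CCCC)(CCCC)CCCC.CCCC[N+](CCCC)(CCCC)CCCC.CCCC[N+](CCCC)(CCCC)CCCC.OP(=O)([O-])OP(=O)([O-])[O-]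
Why: SN2 displacement of a primary allylic bromide by the diphosphate trianion in a dipolar aprotic solvent (Davisson–Poulter-type diphosphorylation); the lipophilic counter-ion makes the diphosphate soluble and nucleophilic, and the disubstituted alkene terminus disfavours SN2' attack.

**Step 2**
Reactants: 3 (2S)-naringenin; 2 dimethylallyl diphosphate
Product: 5 (2S)-3',5'-diprenylnaringenin, via (2S)-3'-prenylnaringenin 4 (not isolated)
Conditions: recombinant soluble aromatic prenyltransferase (ABBA fold, CloQ/NovQ family, variant selected for double ortho transfer), 2 (3 equiv in total, in portions), Tris·HCl buffer pH 7.5, 5% DMSO, 30 °C; EtOAc extraction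
Reagents that add atoms: dimethylallyl diphosphate 2 (second equivalent for the C5' prenyl group), CC(C)=CCOP(=O)(O)OP(=O)(O)O
Why: This is an enzymatic Friedel–Crafts alkylation that consumes two molecules of 2, one for each new aryl–CH2 bond: the prenyltransferase ionises the first to a dimethylallyl cation–diphosphate ion pair held by cation–π contacts above ring B, C3' (ortho to the hydrogen-bonded 4'-hydroxyl) attacks C1 of the cation, and loss of the C3' proton restores the arene to give 4. Because ring B rotates about the C1'–C2 bond, the remaining ortho carbon C5' of 4 can be presented to the same site after rebinding, and transfer from a second molecule of 2 gives 5. The closest known reaction type is the ortho C-prenylation of 4-hydroxyphenyl substrates, flavanones included, by soluble ABBA-fold enzymes, together with the double ortho-prenylation of 4-hydroxycinnamate by plant UbiA-type enzymes. No ring is closed and no stereocentre is formed; C2 is a spectator and should not epimerise at pH 7.5 and 30 °C. The selectivities required are ring B over the intrinsically more nucleophilic C6 and C8 of ring A, carbon over the phenolic oxygens, attack through C1 rather than C3 of the prenyl unit, and double over single transfer. All of these are secured by the binding orientation in the active site and not by the substrate, so the enzyme (wild type or a variant with the pocket enlarged next to the first prenyl group) has to be chosen by screening a small panel for formation of 5.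

**Step 3**
Reactants: 5 (2S)-3',5'-diprenylnaringenin
Product: 6 (2S)-7-O-triisopropylsilyl-3',5'-diprenylnaringenin
Conditions: TIPSCl (1.1 equiv), imidazole (2.2 equiv), DMF, 0 °C
Reagents that add atoms: chlorotriisopropylsilane, CC(C)[Si](Cl)(C(C)C)C(C)C
Why: Selective O-silylation of the most acidic and only unhindered phenol: the 7-hydroxyl is a vinylogous acid para to the C4 carbonyl, the 5-hydroxyl is locked in a hydrogen bond to C4=O, and the 4'-hydroxyl is shielded by two ortho prenyl groups from the bulky silyl chloride. Imidazole at 0 °C is too weak a base to open ring C.

**Step 4**
Reactants: 6 (2S)-7-O-triisopropylsilyl-3',5'-diprenylnaringenin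
Product: 7 (2S)-4'-O-methyl-7-O-triisopropylsilyl-3',5'-diprenylnaringenin
Conditions: TMSCHN2 (hexanes, 3 equiv), i-Pr2NEt (1.2 equiv), MeCN–MeOH 9:1, rt
Reagents that add atoms: trimethylsilyldiazomethane, C[Si](C)(C)C=[N+]=[N-]
Why: O-methylation of a phenol by a diazoalkane (Aoyama–Shioiri conditions): proton transfer from the phenol and methanolysis of the C–Si bond generate a methyldiazonium–phenoxide pair that collapses to the aryl methyl ether with loss of N2. The chelated 5-hydroxyl is too weakly acidic to enter this cycle, and the near-neutral medium should spare C2 and the silyl ether.

**Step 5**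
Reactants: 7 (2S)-4'-O-methyl-7-O-triisopropylsilyl-3',5'-diprenylnaringenin
Product: 9 (2S)-5'-[(E)-3-hydroxy-3-methylbut-1-enyl]-4'-O-methyl-3'-prenyl-7-O-triisopropylsilylnaringenin, via tertiary allylic hydroperoxide 8 (not isolated)
Conditions: O2, 5,10,15,20-tetraphenylporphyrin (cat.), CH2Cl2, visible light, 0 °C, to partial conversion; then PPh3, 0 °C to rt
Reagents that add atoms: dioxygen (as singlet oxygen), O=O
Why: Schenck ene reaction of singlet oxygen with one trisubstituted prenyl alkene: abstraction of a benzylic hydrogen on the more substituted side of the alkene places oxygen on the tertiary carbon and moves the double bond into conjugation with ring B as the E isomer, and triphenylphosphine then reduces the O–O bond of 8. The reaction is stopped at partial conversion because the two prenyl groups are equivalent; 9 is separated from recovered 7 (recycled), from the regioisomer formed by methyl hydrogen abstraction and from doubly oxidised material.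

**Step 6**
Reactants: 9 (2S)-5'-[(E)-3-hydroxy-3-methylbut-1-enyl]-4'-O-methyl-3'-prenyl-7-O-triisopropylsilylnaringenin
Product: 10 (2S)-5,7-dihydroxy-2-{3-[(E)-3-hydroxy-3-methylbut-1-enyl]-4-methoxy-5-(3-methylbut-2-enyl)phenyl}chroman-4-one
Conditions: TBAF (1.2 equiv), AcOH (1.2 equiv), THF, 0 °C
Reagents that add atoms: none
Why: Fluoride cleavage of an aryl silyl ether, driven by the Si–F bond strength and the good leaving ability of the 7-phenoxide; the acetic acid buffer keeps the medium neither basic enough to open ring C nor acidic enough to ionise the tertiary allylic alcohol.

## Compound list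

1 | 1-bromo-3-methylbut-2-ene (prenyl bromide) | CC(C)=CCBr | starting material
2 | dimethylallyl diphosphate (drawn as free acid, handled as tris(ammonium) salt) | CC(C)=CCOP(=O)(O)OP(=O)(O)O | intermediate
3 | (2S)-naringenin, (2S)-5,7-dihydroxy-2-(4-hydroxyphenyl)chroman-4-one | Oc1ccc([C@@H]2CC(=O)c3c(O)cc(O)cc3O2)cc1 | starting material
4 | (2S)-3'-prenylnaringenin | CC(C)=CCc1cc([C@@H]2CC(=O)c3c(O)cc(O)cc3O2)ccc1O | intermediate
5 | (2S)-3',5'-diprenylnaringenin, (2S)-5,7-dihydroxy-2-[4-hydroxy-3,5-bis(3-methylbut-2-enyl)phenyl]chroman-4-one | CC(C)=CCc1cc([C@@H]2CC(=O)c3c(O)cc(O)cc3O2)cc(CC=C(C)C)c1O | intermediate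
6 | (2S)-7-O-triisopropylsilyl-3',5'-diprenylnaringenin | CC(C)=CCc1cc([C@@H]2CC(=O)c3c(O)cc(O[Si](C(C)C)(C(C)C)C(C)C)cc3O2)cc(CC=C(C)C)c1O | intermediate
7 | (2S)-4'-O-methyl-7-O-triisopropylsilyl-3',5'-diprenylnaringenin | COc1c(CC=C(C)C)cc([C@@H]2CC(=O)c3c(O)cc(O[Si](C(C)C)(C(C)C)C(C)C)cc3O2)cc1CC=C(C)C | intermediate
8 | (2S)-5'-[(E)-3-hydroperoxy-3-methylbut-1-enyl]-4'-O-methyl-3'-prenyl-7-O-triisopropylsilylnaringenin | COc1c(/C=C/C(C)(C)OO)cc([C@@H]2CC(=O)c3c(O)cc(O[Si](C(C)C)(C(C)C)C(C)C)cc3O2)cc1CC=C(C)C | intermediate
9 | (2S)-5'-[(E)-3-hydroxy-3-methylbut-1-enyl]-4'-O-methyl-3'-prenyl-7-O-triisopropylsilylnaringenin | COc1c(/C=C/C(C)(C)O)cc([C@@H]2CC(=O)c3c(O)cc(O[Si](C(C)C)(C(C)C)C(C)C)cc3O2)cc1CC=C(C)C | intermediate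
10 | (2S)-5,7-dihydroxy-2-{3-[(E)-3-hydroxy-3-methylbut-1-enyl]-4-methoxy-5-(3-methylbut-2-enyl)phenyl}chroman-4-one | COc1c(/C=C/C(C)(C)O)cc([C@@H]2CC(=O)c3c(O)cc(O)cc3O2)cc1CC=C(C)C | target

## Step count and risk

Total step count: 6. Longest linear sequence: 6 steps (1 to 2 to 5 to 6 to 7 to 9 to 10), or 5 steps counted from (2S)-naringenin 3.

**Step 2 (key step).**
- Risk: the transfer may stall after the first prenyl group, because 4 with its new ortho substituent may no longer fit the pocket in the orientation that presents C5'. The enzyme may also misbind the substrate and transfer the prenyl group to O4', O7, C6 or C8. Slow turnover would let 2 hydrolyse, and the lipophilic product may inhibit the enzyme.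
- Fallback: it sets out from 3 and rejoins the route at 6, replacing steps 2 and 3. Each prenyl unit is first tethered to the 4'-oxygen and then moved to the ortho carbon by a sigmatropic shift, so that ring B selectivity is enforced by intramolecularity. Silylation of 3 (TIPSCl, imidazole, DMF, 0 °C) should give (2S)-7-O-triisopropylsilylnaringenin F1. O-Allylation with tert-butyl 2-methylbut-3-en-2-yl carbonate and catalytic Pd(PPh3)4 in THF at 0 °C should give the tertiary ether, (2S)-4'-O-(1,1-dimethylallyl)-7-O-triisopropylsilylnaringenin F2. An aromatic Claisen rearrangement (toluene, 110–120 °C, or catalytic Eu(fod)3 in CHCl3 at 50 °C) transfers the chain to C3' with allylic inversion, so that the 1,1-dimethylallyl ether delivers a normal prenyl group, giving (2S)-7-O-triisopropylsilyl-3'-prenylnaringenin F3. A second O-allylation gives (2S)-4'-O-(1,1-dimethylallyl)-7-O-triisopropylsilyl-3'-prenylnaringenin F4, and a second Claisen rearrangement, which can end only at the free ortho carbon C5', gives 6.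

**Step 5.**
- Risk: the oxidation is expected to be unselective in two ways. It cannot distinguish the two equivalent prenyl groups, so oxidation of both competes. It can also abstract hydrogen from the cis methyl group instead of the benzylic methylene, which puts the oxygen on the secondary carbon. Both lower the amount of 9 per pass and make the chromatography demanding.
- Fallback: it sets out from 7 and rejoins at 9, and it fixes the regiochemistry by mechanism. Hydroxyselenation of one prenyl group with N-(phenylseleno)phthalimide, water and catalytic camphorsulfonic acid in CH2Cl2 should add in the Markovnikov sense to give the β-hydroxy selenide, (2S)-5'-[3-hydroxy-3-methyl-2-(phenylselanyl)butyl]-4'-O-methyl-3'-prenyl-7-O-triisopropylsilylnaringenin F5 (mixture of epimers at the selenium-bearing carbon), which is separated from recovered 7. Oxidation with aqueous H2O2 in THF at 0 °C gives the selenoxide, (2S)-5'-[3-hydroxy-3-methyl-2-(phenylseleninyl)butyl]-4'-O-methyl-3'-prenyl-7-O-triisopropylsilylnaringenin F6. Its syn-elimination can take only a benzylic hydrogen, because the carbinol carbon bears none, and so should give the E alkene 9 alone. The statistical choice between the two prenyl groups remains and is again handled by partial conversion and recycling.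

**Step 4.**
- Risk: methylation of the hindered, weakly acidic 4'-hydroxyl may be slow. During a long reaction the 7-O-silyl ether may be lost by methanolysis, followed by methylation at O7, or the amine may promote opening of ring C through the ring B phenoxide, with loss of configuration at C2.
- Fallback: it sets out from 6 and rejoins at 7 in one operation and makes no new compound. A Mitsunobu etherification with methanol (1.5 equiv), PPh3 and diisopropyl azodicarboxylate in THF at 0 °C activates the alcohol as a methoxyphosphonium ion, which the phenol attacks. No amine base and no protic co-solvent are present, and the chelated 5-hydroxyl is not acidic enough to take part.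

**Step 6.**
- Risk: the tertiary allylic alcohol may ionise or dehydrate if the medium turns acidic, and the 7-phenoxide may drive retro-oxa-Michael opening with epimerisation at C2 if the fluoride is insufficiently buffered.
- Fallback: it sets out from 7 and rejoins at 10 by reversing the order of the last two operations, so that the silyl group is removed before the sensitive alcohol exists. Desilylation of 7 (TBAF, AcOH, THF, 0 °C) gives (2S)-4'-O-methyl-3',5'-diprenylnaringenin F7. Photooxygenation as in step 5 gives the hydroperoxide, (2S)-5'-[(E)-3-hydroperoxy-3-methylbut-1-enyl]-4'-O-methyl-3'-prenylnaringenin F8, which triphenylphosphine reduces to 10. The free 7-hydroxyl is an acyl-conjugated phenol and should tolerate singlet oxygen in a neutral, aprotic medium.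

## Further compounds

F1 | step 2 | (2S)-7-O-triisopropylsilylnaringenin | Oc1ccc([C@@H]2CC(=O)c3c(O)cc(O[Si](C(C)C)(C(C)C)C(C)C)cc3O2)cc1
F2 | step 2 | (2S)-4'-O-(1,1-dimethylallyl)-7-O-triisopropylsilylnaringenin | C=CC(C)(C)Oc1ccc([C@@H]2CC(=O)c3c(O)cc(O[Si](C(C)C)(C(C)C)C(C)C)cc3O2)cc1
F3 | step 2 | (2S)-7-O-triisopropylsilyl-3'-prenylnaringenin | CC(C)=CCc1cc([C@@H]2CC(=O)c3c(O)cc(O[Si](C(C)C)(C(C)C)C(C)C)cc3O2)ccc1O
F4 | step 2 | (2S)-4'-O-(1,1-dimethylallyl)-7-O-triisopropylsilyl-3'-prenylnaringenin | C=CC(C)(C)Oc1ccc([C@@H]2CC(=O)c3c(O)cc(O[Si](C(C)C)(C(C)C)C(C)C)cc3O2)cc1CC=C(C)C
F5 | step 5 | (2S)-5'-[3-hydroxy-3-methyl-2-(phenylselanyl)butyl]-4'-O-methyl-3'-prenyl-7-O-triisopropylsilylnaringenin (mixture of epimers at the selenium-bearing carbon) | COc1c(CC([Se]c4ccccc4)C(C)(C)O)cc([C@@H]2CC(=O)c3c(O)cc(O[Si](C(C)C)(C(C)C)C(C)C)cc3O2)cc1CC=C(C)C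
F6 | step 5 | (2S)-5'-[3-hydroxy-3-methyl-2-(phenylseleninyl)butyl]-4'-O-methyl-3'-prenyl-7-O-triisopropylsilylnaringenin (mixture of stereoisomers in the side chain) | COc1c(CC([Se](=O)c4ccccc4)C(C)(C)O)cc([C@@H]2CC(=O)c3c(O)cc(O[Si](C(C)C)(C(C)C)C(C)C)cc3O2)cc1CC=C(C)C
F0 | step 4 | none | none
F7 | step 6 | (2S)-4'-O-methyl-3',5'-diprenylnaringenin | COc1c(CC=C(C)C)cc([C@@H]2CC(=O)c3c(O)cc(O)cc3O2)cc1CC=C(C)C
F8 | step 6 | (2S)-5'-[(E)-3-hydroperoxy-3-methylbut-1-enyl]-4'-O-methyl-3'-prenylnaringenin | COc1c(/C=C/C(C)(C)OO)cc([C@@H]2CC(=O)c3c(O)cc(O)cc3O2)cc1CC=C(C)C
A1 | alternative 1 | (1S)-3-[2,4-bis(tert-butyldimethylsilyloxy)-6-(trifluoromethanesulfonyloxy)phenyl]-1-{3-[(E)-3-hydroxy-3-methylbut-1-enyl]-4-methoxy-5-(3-methylbut-2-enyl)phenyl}-3-(triethylsilyloxy)propan-1-ol, either epimer at the silyloxy carbon | COc1c(/C=C/C(C)(C)O)cc([C@@H](O)CC(O[Si](CC)(CC)CC)c2c(O[Si](C)(C)C(C)(C)C)cc(O[Si](C)(C)C(C)(C)C)cc2OS(=O)(=O)C(F)(F)F)cc1CC=C(C)C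
A2 | alternative 1 | (2S)-4-(triethylsilyloxy)flavan 5,7-bis(tert-butyldimethylsilyl) ether with the ring B substituents of the target, either epimer at C4 | COc1c(/C=C/C(C)(C)O)cc([C@@H]2CC(O[Si](CC)(CC)CC)c3c(O[Si](C)(C)C(C)(C)C)cc(O[Si](C)(C)C(C)(C)C)cc3O2)cc1CC=C(C)C
A3 | alternative 2 | (3S)-3-[3,5-bis(allyloxy)-2-bromophenoxy]-3-{3-[(E)-3-hydroxy-3-methylbut-1-enyl]-4-methoxy-5-(3-methylbut-2-enyl)phenyl}-N-methoxy-N-methylpropanamide | COc1c(/C=C/C(C)(C)O)cc([C@H](CC(=O)N(C)OC)Oc2cc(OCC=C)cc(OCC=C)c2Br)cc1CC=C(C)C
A4 | alternative 2 | (2S)-5,7-bis(allyloxy)flavanone with the ring B substituents of the target | COc1c(/C=C/C(C)(C)O)cc([C@@H]2CC(=O)c3c(OCC=C)cc(OCC=C)cc3O2)cc1CC=C(C)C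
A5 | alternative 3 | 2-diazo-1-{2,4-bis(tert-butyldimethylsilyloxy)-6-[3-((E)-3-methyl-3-(triethylsilyloxy)but-1-enyl)-4-methoxy-5-(3-methylbut-2-enyl)benzyloxy]phenyl}ethanone | COc1c(/C=C/C(C)(C)O[Si](CC)(CC)CC)cc(COc2cc(O[Si](C)(C)C(C)(C)C)cc(O[Si](C)(C)C(C)(C)C)c2C(=O)C=[N+]=[N-])cc1CC=C(C)C
A6 | alternative 3 | (2S)-flavanone 5,7-bis(tert-butyldimethylsilyl) ether with the side-chain alcohol as its triethylsilyl ether | COc1c(/C=C/C(C)(C)O[Si](CC)(CC)CC)cc([C@@H]2CC(=O)c3c(O[Si](C)(C)C(C)(C)C)cc(O[Si](C)(C)C(C)(C)C)cc3O2)cc1CC=C(C)C
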